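In a one-step world, electrophile + nucleophile → target, each turnover costs one nucleophile, and one rate constant read off the runs gives you your quick number. I would test that cost before trusting it.

the same everywhere: gas 130 mM (held)
- spring: electrophile 0.45 M; nucleophile 0.33 M; run made earlier
- summer: electrophile 0.15 M; nucleophile 0.33 M; run made earlier
- north-west: electrophile 0.30 M; nucleophile 0.330 M; time 15 h
- south: electrophile 0.30 M; nucleophile 0.660 M; time 15 h
- south-west: electrophile 0.30 M; nucleophile 1.30 M; time 15 h

| run | time / h | electrophile / % | target / % |
|---|---|---|---|
| spring | 0.500 | 97 | 3 |
| spring | 1.33 | 91 | 8 |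
| spring | 2.50 | 89 | 8 |
| spring | 4.00 | 82 | 17 |
| spring | 5.00 | 77 | 16 |
| spring | 8.00 | 70 | 26 |
| spring | 10.0 | 73 | 30 |
| summer | 1.33 | 89 | 7 |
| summer | 2.50 | 82 | 15 |
| summer | 4.00 | 75 | 23 |
| summer | 5.00 | 75 | 25 |
| summer | 6.00 | 71 | 28 |
| summer | 8.00 | 62 | 34 |
| summer | 10.0 | 57 | 40 |

(each reading ± 2 percentage points)

1. part of the electrophile that has reacted at the end, north-west
2. part of the electrophile that has reacted at the end, south
3. part of the electrophile that has reacted at the end, south-west
4. what raising the concentration of nucleophile from its lowest to its highest value here does to the part of the electrophile that has reacted (changes below 5 percentage points count as none) (it falls / it rises / no change)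

- the numbers in the tables scatter with a standard deviation of 2 percentage points
- at the start none of the gas is in solution

Both runs start from 0.33 M of nucleophile. So for each I take the last target reading, turn it into a pseudo-first-order constant (the log of charged over remaining electrophile, divided by time) and set it against the average turnover count, half the electrophile turned by then:

summer: 0.0511 h⁻¹ at 0.0300 M

spring: 0.0357 h⁻¹ at 0.0675 M

The constant is lower at the higher count. A straight line back to a count of zero gives, per unit of nucleophile, k = 0.00320 L mol⁻¹ min⁻¹. Its slope gives the price = 2.14, nucleophile lost per target made. That is a reading from two scattered points, but it stands above one.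

With that price held constant, I reckon:

part of electrophile left = (c(nucleophile) − price·c(electrophile)) / (c(nucleophile)·exp(k·(c(nucleophile) − price·c(electrophile))·t) − price·c(electrophile))

reacted: north-west 38.6%, south 66.1%, south-west 91.8%

Your forecast says 45%, 53% and 60%, and for the trend with more nucleophile, it rises, with the caution “Nucleophile was never varied, so its effect is a guess”. We share the direction, but at south-west mine stands higher, by 32 percentage points.

The flask gives 43.2% at north-west, 70.0% at south and 93.4% at south-west, against my 38.6%, 66.1% and 91.8%. From lowest to highest nucleophile, it rises, by 50 points.

    electrophile + acid set free → side product (k = 0.00349 L mol⁻¹ min⁻¹)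
    electrophile + nucleophile → acid set free + target (k = 0.00336 L mol⁻¹ min⁻¹)
    acid set free + free base ⇌ salt of the base, settled at all times (K = 10300 L mol⁻¹)
    nucleophile + acid set free ⇌ protonated nucleophile, settled at all times (K = 25000 L mol⁻¹)
    gas ⇌ free base, rate k5*(csat - [free base]) (kL = 0.268 min⁻¹)

Now take the neighbour of south-west with 0.52 M of nucleophile, the other charges and the time unchanged. The same k and price give 55.8% reacted, and that neighbour gives 60.2%. Its free nucleophile ends at 38% of its charge, a loss of 0.323 M against 0.181 M of target. So its price averages 1.78. The remainder of that loss stands in the neighbour as protonated nucleophile, 0.142 M after 15.0 h.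

The earlier runs and the new flask stem from a simulated flask for an exercise, noise included.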